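The earlier runs and the new flask are simulated for an exercise.

Slowness was what I noticed first: the solid substrate left both earlier runs at a steady pace, and I took that pace as my clock.

all flasks: gas phase 0.67 mM (held)

| flask | solid substrate | remark | time |
|---|---|---|---|
| east | 0.0085 M | run made earlier |  |
| south | 0.013 M | run made earlier |  |
| flask | 0.017 M |  | 4.0 min |

| run | time / min | target / % | solid substrate / % |
|---|---|---|---|
| east | 0.250 | 2.6 | 89.4 |
| east | 0.667 | 12.0 | 72.2 |
| east | 1.33 | 28.1 | 46.7 |
| east | 2.00 | 39.7 | 21.0 |
| east | 3.00 | 49.3 | 0 |
| east | 4.00 | 39.3 | 0 |
| east | 5.00 | 31.4 | 0.1 |
| south | 0.667 | 7.8 | 82.2 |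
| south | 1.33 | 18.0 | 65.2 |
| south | 2.00 | 26.1 | 48.6 |
| south | 3.00 | 35.1 | 24.8 |
| south | 4.00 | 42.9 | 0.9 |
| south | 5.00 | 38.2 | 0 |

(readings scatter by 0.3 percentage points)

- as a solid, counted per litre of solution: solid substrate
- at the start none of the solid substrate is in solution
- at the start none of the gas phase is in solution

* the target standing at 4.0 min, as a percentage of the solid substrate charged
* the change that raises the amount of target at 4.0 min, in percent of the solid substrate charged most ("none" if none brings more than 2 percentage points) (autumn / summer / dusk / midnight / none)
* amount of target at 4.0 min, in percent of the solid substrate charged, after autumn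

- autumn: doubling the solubility of the solid substrate, all else as stated
- summer: doubling the transfer coefficient of the gas phase, all else as stated
- dusk: doubling the dissolution coefficient of the solid substrate, all else as stated
- midnight: doubling the saturation concentration of gas phase, all else as stated

1. In the south run the solid substrate fell from 82.2% to 24.8% between 0.667 min and 3.00 min, a pace of 0.246 /min as a fraction of its charge. The east run gave 0.384 /min. These paces stand in the ratio 1.56, close to the inverse ratio of the charges, 1.53, so I read a nearly fixed amount dissolved per minute: roughly zero-order dissolution.

2. Scaled to the flask's charge, this gave me 5.32 min. I call this the clearing time: the charge divided by what dissolves per minute.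

3. At one end, solid outlasts the reading, and I took target to follow one curve in amount. East's 39.7% at 2.00 min, rescaled to south's charge, is 26.0%, against south's 26.1%. At the other end, solid clears early and target falls, as in the east run, from 49.3% at 3.00 min to 39.3% at 4.00 min.

4. The flask's clearing time is longer than 4.0 min, so it belongs to the first end. South's 42.9% at 4.00 min, rescaled, gave me 32.8% for the flask, and its clearing time gave me 24.7% solid left.

The forecast said 32.9% for the flask and 38% after autumn, and it chose autumn on the ground that “Faster dissolution helps most”.

The simulation gave 32.6%, dusk and 38.9%.

    solid substrate ⇌ starting material, rate k1*(cs1 - [starting material]) while solid is left; crystals form when [starting material] > cs1 (solubility = 9.80 mM, k = 0.00650 /s)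
    gas phase ⇌ dissolved gas, rate k2*(csat - [dissolved gas]) (kL = 15.0 /s)
    starting material + dissolved gas ⇌ target (K = 11000 /M, k = 61.0 /M/s)
    target ⇌ isomer of the product (K = 3.30, k = 0.00890 /s)

The flask held 24.2% solid substrate at 4.00 min, against my 24.7%. The choice parted from the forecast: dusk gained 8.3 percentage points, autumn 6.3 points. A neighbouring flask, the same charge read at 2.5 min, took the same reckoning. Its clearing time predicted 53.0% solid left. South's mean target at 2.00 min and 3.00 min, which brackets that time, rescaled to 23.4%. That neighbouring flask held 51.5% solid substrate and 23.8% target.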